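**Plan**

1. Convention: azulene locants (C1 acetoxy carbon, C3 carbinol, C3a/C8a ring fusion, C4 and C8 acyloxy carbons, C6 ring methyl); β is the face of the C8a methyl. Retrosynthesis cuts the three ester C–O bonds, traces the C1/C3/C4/C8 oxygenation back to a 4-methoxy-8a-methyl-dihydroazulen-1-one, and then cuts C8a–C3a and C8a–C8 together.
2. Enabling feature: the ring C3a–C4–C5–C6–C7–C8 has oxygen at C4 and methyl at C6 (the 1,3 pattern of 3-methylanisole) and is completed by C8a, a quaternary methyl carbon next to the oxygenated C1, i.e. an acyl(methyl)carbene carbon. A benzene ring plus one inserted carbon therefore gives the whole seven-membered ring.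
3. Forward: asymmetric conjugate addition joins arene and chain, the α-diazo ethyl ketone is made, and one Rh(II) event closes the cyclopentanone (with a cyclopropane) and then, by norcaradiene opening, the seven-membered ring, which is the last ring formed.
4. Stereochemistry: C3 from (S)-BINAP, relayed to C8a in the Buchner step; C3a by equilibration; C3 is then erased and rebuilt as the 3β-carbinol by epoxidation; the C1 and C4 carbinols by hydride delivery from the 3β-OH; C8 by α-epoxidation and Mitsunobu inversion.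

Key step: step 4

Step 1
Reactants: 1 (2-methoxy-4-methylphenyl)boronic acid; 2 ethyl (E)-4-methylpent-2-enoate
Product: 3 ethyl (S)-3-(2-methoxy-4-methylphenyl)-4-methylpentanoate
Conditions: Rh(acac)(C2H4)2 (3 mol %), (S)-BINAP, dioxane/H2O 10:1, 100 °C, 1 in excess
Reagents that add atoms: none
Why: Rh(I)/BINAP asymmetric conjugate addition of an arylboronic acid (Hayashi–Miyaura reaction), in which aryl–Rh should add to the α-si face of the (E)-enoate and set C3 as S; the antipodal ligand is the remedy if the sense proves opposite.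

Step 2
Reactants: 3 ethyl (S)-3-(2-methoxy-4-methylphenyl)-4-methylpentanoate
Product: 4 (S)-3-(2-methoxy-4-methylphenyl)-4-methylpentanoic acid
Conditions: LiOH, THF/MeOH/H2O, 50 °C; then aq. HCl
Reagents that add atoms: lithium hydroxide [Li+].[OH-] (oxygen of the carboxyl OH)
Why: Saponification of an ethyl ester; the stereocentre is β to the carboxyl group and cannot epimerise.

Step 3
Reactants: 4 (S)-3-(2-methoxy-4-methylphenyl)-4-methylpentanoic acid
Product: 6 (S)-2-diazo-5-(2-methoxy-4-methylphenyl)-6-methylheptan-3-one, via acid chloride 5 (not isolated)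
Conditions: (COCl)2, DMF (cat.), CH2Cl2, 0 °C to rt, evaporate; CH3CHN2 (3 equiv, Et2O, freshly made from N-ethyl-N-nitrosourea/KOH), −20 to 0 °C
Reagents that add atoms: diazoethane CC=[N+]=[N-]; oxalyl chloride ClC(=O)C(=O)Cl (chlorine of 5 only)
Why: Acylation of a diazoalkane by an acid chloride (diazoketone synthesis of the Arndt–Eistert type) places the diazo group unambiguously on the methyl-bearing carbon, with a second equivalent of diazoethane taking up HCl.

Step 4
Reactants: 6 (S)-2-diazo-5-(2-methoxy-4-methylphenyl)-6-methylheptan-3-one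
Product: 8 3α-isopropyl-4-methoxy-6,8aβ-dimethyl-3,8a-dihydroazulen-1(2H)-one, via norcaradiene 7 (not isolated)
Conditions: Rh2(OAc)4 (1 mol %), CH2Cl2, reflux, slow addition of 6 at high dilution
Reagents that add atoms: none
Why: Intramolecular Buchner reaction: the rhodium carbenoid from 6 adds across the bond between the ipso carbon and the unsubstituted ortho carbon of the arene to give norcaradiene 7, and thermal disrotatory 6π-electrocyclic opening of the cyclopropane bond C3a–C8 releases the ring strain and expands the benzene ring by the carbene carbon to cycloheptatriene 8. The closest known reaction type is the Rh(II)-catalysed cyclisation of 2-diazo-5-arylpentan-3-ones to 8a-methyl-dihydroazulenones. The cyclopentanone is closed by the [2+1] cycloaddition (carbene carbon to ipso carbon, five-membered ring fused to the cyclopropane) and the seven-membered ring by the electrocyclic ring opening, so it is the last ring to form. C8a is the only new stereocentre that survives and is controlled by C3: in the envelope-like transition state the isopropyl group avoids the arene plane (allylic strain with the methoxy-bearing ortho carbon) and points to the arene face remote from the carbenoid, which places it anti to the C8a methyl. The step needs regioselectivity for the unsubstituted ortho position, secured by the methoxy group blocking the other one, and chemoselectivity for arene addition over 1,5 C–H insertion at the isopropyl methine and over 1,2-hydride shift, for which the electron-rich arene, the carboxylate catalyst and slow addition are relied on.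

Step 5
Reactants: 8 3α-isopropyl-4-methoxy-6,8aβ-dimethyl-3,8a-dihydroazulen-1(2H)-one
Product: 9 4,4-ethylenedioxy-3α-isopropyl-6,8aβ-dimethyl-2,3,3aα,4-tetrahydroazulen-1(8aH)-one
Conditions: ethylene glycol (5 equiv), PPTS (cat.), benzene, 50 °C
Reagents that add atoms: ethylene glycol OCCO
Why: Acid-catalysed acetal exchange of a methyl enol ether: protonation at C3a gives the C4 oxocarbenium ion, which the diol traps, and under these equilibrating conditions the trans ring fusion (3a-H α) should result because C4 then lies anti to the C3 isopropyl group, while the hindered C1 ketone stays free.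

Step 6
Reactants: 9 4,4-ethylenedioxy-3α-isopropyl-6,8aβ-dimethyl-2,3,3aα,4-tetrahydroazulen-1(8aH)-one
Product: 10 4,4-ethylenedioxy-3-isopropyl-6,8aβ-dimethyl-3aα,4-dihydroazulen-1(8aH)-one
Conditions: IBX, 4-methoxypyridine N-oxide, DMSO, rt
Reagents that add atoms: none
Why: IBX-mediated α,β-dehydrogenation of a ketone; C2 is the only enolisable position (C8a is quaternary), so only the C2=C3 enone can form, and the C3 centre, having relayed its information to C8a, is removed.

Step 7
Reactants: 10 4,4-ethylenedioxy-3-isopropyl-6,8aβ-dimethyl-3aα,4-dihydroazulen-1(8aH)-one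
Product: 11 2β,3β-epoxy-4,4-ethylenedioxy-3α-isopropyl-6,8aβ-dimethyl-2,3,3aα,4-tetrahydroazulen-1(8aH)-one
Conditions: 30 % H2O2, NaOH (cat.), MeOH, 0 °C
Reagents that add atoms: hydrogen peroxide OO
Why: Weitz–Scheffer nucleophilic epoxidation, in which hydroperoxide should add to C3 on the β face because the α face of C3 is screened by the C3a–H and the α oxygen of the peri C4 dioxolane, as is usual for trans-fused bicyclic cyclopentenones of the steroidal 15-en-17-one type.

Step 8
Reactants: 11 2β,3β-epoxy-4,4-ethylenedioxy-3α-isopropyl-6,8aβ-dimethyl-2,3,3aα,4-tetrahydroazulen-1(8aH)-one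
Product: 12 4,4-ethylenedioxy-3β-hydroxy-3α-isopropyl-6,8aβ-dimethyl-2,3,3aα,4-tetrahydroazulen-1(8aH)-one
Conditions: SmI2 (2.2 equiv), THF/MeOH, −90 °C
Reagents that add atoms: none
Why: SmI2 reduction of an α,β-epoxy ketone cleaves the C2–O bond through the ketyl and gives the β-hydroxy ketone, leaving the C3–O bond and hence the 3β-OH untouched.

Step 9
Reactants: 12 4,4-ethylenedioxy-3β-hydroxy-3α-isopropyl-6,8aβ-dimethyl-2,3,3aα,4-tetrahydroazulen-1(8aH)-one
Product: 13 4,4-ethylenedioxy-3α-isopropyl-6,8aβ-dimethyl-1,2,3,3aα,4,8a-hexahydroazulene-1α,3β-diol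
Conditions: Me4NBH(OAc)3, MeCN/AcOH, −30 °C
Reagents that add atoms: none
Why: Evans–Saksena reduction: the tertiary 3β-OH exchanges onto boron and delivers hydride intramolecularly to the β face of the C1 ketone, which should give the 1α-alcohol (1,3-anti diol), the opposite of external hydride attack anti to the angular methyl.

Step 10
Reactants: 13 4,4-ethylenedioxy-3α-isopropyl-6,8aβ-dimethyl-1,2,3,3aα,4,8a-hexahydroazulene-1α,3β-diol
Product: 14 1α-acetoxy-4,4-ethylenedioxy-3α-isopropyl-6,8aβ-dimethyl-1,2,3,3aα,4,8a-hexahydroazulen-3β-ol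
Conditions: Ac2O, pyridine, DMAP (cat.), CH2Cl2, 0 °C
Reagents that add atoms: acetic anhydride CC(=O)OC(C)=O
Why: DMAP-catalysed acetylation distinguishes the secondary C1 hydroxyl from the tertiary C3 hydroxyl.

Step 11
Reactants: 14 1α-acetoxy-4,4-ethylenedioxy-3α-isopropyl-6,8aβ-dimethyl-1,2,3,3aα,4,8a-hexahydroazulen-3β-ol
Product: 15 1α-acetoxy-3β-hydroxy-3α-isopropyl-6,8aβ-dimethyl-1,2,3,3aα-tetrahydroazulen-4(8aH)-one
Conditions: PPTS, acetone/H2O, 40 °C
Reagents that add atoms: water O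
Why: Mild acid hydrolysis of the dienyl dioxolane (stabilised oxocarbenium ion) frees the C4 ketone as the conjugated 5,7-dienone; the tertiary aldol-type alcohol should tolerate PPTS and C3a stays in its more stable trans-fused form.

Step 12
Reactants: 15 1α-acetoxy-3β-hydroxy-3α-isopropyl-6,8aβ-dimethyl-1,2,3,3aα-tetrahydroazulen-4(8aH)-one
Product: 16 1α-acetoxy-7α,8α-epoxy-3β-hydroxy-3α-isopropyl-6,8aβ-dimethyl-1,2,3,3aα,7,8-hexahydroazulen-4(8aH)-one
Conditions: mCPBA, NaHCO3, CH2Cl2, 0 °C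
Reagents that add atoms: mCPBA OOC(=O)c1cccc(Cl)c1
Why: Prilezhaev epoxidation of a 2,4-dienone takes the more electron-rich γ,δ alkene (C7=C8) and should occur on the α face, anti to the adjacent angular methyl.

Step 13
Reactants: 16 1α-acetoxy-7α,8α-epoxy-3β-hydroxy-3α-isopropyl-6,8aβ-dimethyl-1,2,3,3aα,7,8-hexahydroazulen-4(8aH)-one
Product: 17 1α-acetoxy-3β,8α-dihydroxy-3α-isopropyl-6,8aβ-dimethyl-2,3,3aα,5,8,8a-hexahydroazulen-4(1H)-one
Conditions: SmI2 (2.2 equiv), THF/MeOH, −78 °C
Reagents that add atoms: none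
Why: SmI2 reduction of a γ,δ-epoxy enone (vinylogous epoxy ketone opening): two-electron reduction opens the C7–O bond to a dienolate that is protonated at C5, which gives the deconjugated C6=C7 alkene of the target and the 8α allylic alcohol.

Step 14
Reactants: 17 1α-acetoxy-3β,8α-dihydroxy-3α-isopropyl-6,8aβ-dimethyl-2,3,3aα,5,8,8a-hexahydroazulen-4(1H)-one; 18 benzoic acid
Product: 19 1α-acetoxy-8β-benzoyloxy-3β-hydroxy-3α-isopropyl-6,8aβ-dimethyl-2,3,3aα,5,8,8a-hexahydroazulen-4(1H)-one
Conditions: PPh3, DIAD, toluene, 0 °C to rt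
Reagents that add atoms: none
Why: Mitsunobu esterification with SN2 inversion turns the 8α-alcohol into the 8β-benzoate; the only other hydroxyl is tertiary and there is no sp3 β-hydrogen (C8a is quaternary) for elimination.

Step 15
Reactants: 19 1α-acetoxy-8β-benzoyloxy-3β-hydroxy-3α-isopropyl-6,8aβ-dimethyl-2,3,3aα,5,8,8a-hexahydroazulen-4(1H)-one
Product: 20 1α-acetoxy-8β-benzoyloxy-3α-isopropyl-6,8aβ-dimethyl-1,2,3,3aα,4,5,8,8a-octahydroazulene-3β,4α-diol
Conditions: Me4NBH(OAc)3, MeCN/AcOH, −30 °C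
Reagents that add atoms: none
Why: Evans–Saksena reduction directed by the 3β-OH delivers hydride to the β face of the C4 ketone and should give the 4α-alcohol, while the esters and the alkene are inert to the reagent.

Step 16
Reactants: 20 1α-acetoxy-8β-benzoyloxy-3α-isopropyl-6,8aβ-dimethyl-1,2,3,3aα,4,5,8,8a-octahydroazulene-3β,4α-diol; 21 4-acetoxybenzoic acid
Product: 22 1α-acetoxy-4α-(4-acetoxybenzoyloxy)-8β-benzoyloxy-3α-isopropyl-6,8aβ-dimethyl-1,2,3,3aα,4,5,8,8a-octahydroazulen-3β-ol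
Conditions: EDC·HCl, DMAP, CH2Cl2, rt
Reagents that add atoms: none
Why: Steglich esterification acylates the only secondary hydroxyl; the tertiary C3–OH does not react and the acetyl group keeps the phenol from self-acylation.

Step 17
Reactants: 22 1α-acetoxy-4α-(4-acetoxybenzoyloxy)-8β-benzoyloxy-3α-isopropyl-6,8aβ-dimethyl-1,2,3,3aα,4,5,8,8a-octahydroazulen-3β-ol
Product: 23 1α-acetoxy-8β-benzoyloxy-4α-(4-hydroxybenzoyloxy)-3α-isopropyl-6,8aβ-dimethyl-1,2,3,3aα,4,5,8,8a-octahydroazulen-3β-ol (CNP0316187.1)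
Conditions: pyrrolidine (1.2 equiv), CH2Cl2, 0 °C
Reagents that add atoms: none
Why: Aminolysis of an aryl acetate (phenoxide leaving group, further activated by the para ester) is far faster than that of the hindered alkyl acetate, the benzoate or the aroate, so only the phenol should be freed.

**Compound list**

1 | (2-methoxy-4-methylphenyl)boronic acid | COc1cc(C)ccc1B(O)O | starting material
2 | ethyl (E)-4-methylpent-2-enoate | CCOC(=O)/C=C/C(C)C | starting material
3 | ethyl (S)-3-(2-methoxy-4-methylphenyl)-4-methylpentanoate | CCOC(=O)C[C@@H](C(C)C)c1ccc(C)cc1OC | intermediate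
4 | (S)-3-(2-methoxy-4-methylphenyl)-4-methylpentanoic acid | OC(=O)C[C@@H](C(C)C)c1ccc(C)cc1OC | intermediate
5 | (S)-3-(2-methoxy-4-methylphenyl)-4-methylpentanoyl chloride (formed in the flask) | ClC(=O)C[C@@H](C(C)C)c1ccc(C)cc1OC | intermediate
6 | (S)-2-diazo-5-(2-methoxy-4-methylphenyl)-6-methylheptan-3-one | CC(=[N+]=[N-])C(=O)C[C@@H](C(C)C)c1ccc(C)cc1OC | intermediate
7 | norcaradiene valence isomer of 8: cyclopropane C8a–C3a–C8 fused to the cyclopentanone and to a 4-methoxy-6-methylcyclohexa-4,6-diene, 3-isopropyl anti to the 8a-methyl (formed in the flask) | O=C1C[C@@H](C(C)C)[C@@]23C(OC)=CC(C)=C[C@@H]2[C@@]13C | intermediate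
8 | 3α-isopropyl-4-methoxy-6,8aβ-dimethyl-3,8a-dihydroazulen-1(2H)-one | O=C1C[C@@H](C(C)C)C2=C(OC)C=C(C)C=C[C@@]12C | intermediate
9 | 4,4-ethylenedioxy-3α-isopropyl-6,8aβ-dimethyl-2,3,3aα,4-tetrahydroazulen-1(8aH)-one (trans-fused, 5,7-diene) | O=C1C[C@@H](C(C)C)[C@@H]2C3(OCCO3)C=C(C)C=C[C@@]12C | intermediate
10 | 4,4-ethylenedioxy-3-isopropyl-6,8aβ-dimethyl-3aα,4-dihydroazulen-1(8aH)-one (2-en-1-one) | O=C1C=C(C(C)C)[C@@H]2C3(OCCO3)C=C(C)C=C[C@@]12C | intermediate
11 | 2β,3β-epoxy-4,4-ethylenedioxy-3α-isopropyl-6,8aβ-dimethyl-2,3,3aα,4-tetrahydroazulen-1(8aH)-one | O=C1[C@@H]3O[C@]3(C(C)C)[C@@H]2C4(OCCO4)C=C(C)C=C[C@@]12C | intermediate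
12 | 4,4-ethylenedioxy-3β-hydroxy-3α-isopropyl-6,8aβ-dimethyl-2,3,3aα,4-tetrahydroazulen-1(8aH)-one | O=C1C[C@@](O)(C(C)C)[C@@H]2C3(OCCO3)C=C(C)C=C[C@@]12C | intermediate
13 | 4,4-ethylenedioxy-3α-isopropyl-6,8aβ-dimethyl-1,2,3,3aα,4,8a-hexahydroazulene-1α,3β-diol | O[C@H]1C[C@@](O)(C(C)C)[C@@H]2C3(OCCO3)C=C(C)C=C[C@@]12C | intermediate
14 | 1α-acetoxy-4,4-ethylenedioxy-3α-isopropyl-6,8aβ-dimethyl-1,2,3,3aα,4,8a-hexahydroazulen-3β-ol | CC(=O)O[C@H]1C[C@@](O)(C(C)C)[C@@H]2C3(OCCO3)C=C(C)C=C[C@@]12C | intermediate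
15 | 1α-acetoxy-3β-hydroxy-3α-isopropyl-6,8aβ-dimethyl-1,2,3,3aα-tetrahydroazulen-4(8aH)-one (5,7-dien-4-one) | CC(=O)O[C@H]1C[C@@](O)(C(C)C)[C@@H]2C(=O)C=C(C)C=C[C@@]12C | intermediate
16 | 1α-acetoxy-7α,8α-epoxy-3β-hydroxy-3α-isopropyl-6,8aβ-dimethyl-1,2,3,3aα,7,8-hexahydroazulen-4(8aH)-one | CC(=O)O[C@H]1C[C@@](O)(C(C)C)[C@@H]2C(=O)C=C(C)[C@H]3O[C@H]3[C@@]12C | intermediate
17 | 1α-acetoxy-3β,8α-dihydroxy-3α-isopropyl-6,8aβ-dimethyl-2,3,3aα,5,8,8a-hexahydroazulen-4(1H)-one | CC(=O)O[C@H]1C[C@@](O)(C(C)C)[C@@H]2C(=O)CC(C)=C[C@@H](O)[C@@]12C | intermediate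
18 | benzoic acid | OC(=O)c1ccccc1 | starting material
19 | 1α-acetoxy-8β-benzoyloxy-3β-hydroxy-3α-isopropyl-6,8aβ-dimethyl-2,3,3aα,5,8,8a-hexahydroazulen-4(1H)-one | CC(=O)O[C@H]1C[C@@](O)(C(C)C)[C@@H]2C(=O)CC(C)=C[C@H](OC(=O)c3ccccc3)[C@@]12C | intermediate
20 | 1α-acetoxy-8β-benzoyloxy-3α-isopropyl-6,8aβ-dimethyl-1,2,3,3aα,4,5,8,8a-octahydroazulene-3β,4α-diol | CC(=O)O[C@H]1C[C@@](O)(C(C)C)[C@@H]2[C@@H](O)CC(C)=C[C@H](OC(=O)c3ccccc3)[C@@]12C | intermediate
21 | 4-acetoxybenzoic acid | CC(=O)Oc1ccc(cc1)C(=O)O | starting material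
22 | 1α-acetoxy-4α-(4-acetoxybenzoyloxy)-8β-benzoyloxy-3α-isopropyl-6,8aβ-dimethyl-1,2,3,3aα,4,5,8,8a-octahydroazulen-3β-ol | CC(=O)O[C@H]1C[C@@](O)(C(C)C)[C@@H]2[C@@H](OC(=O)c3ccc(OC(C)=O)cc3)CC(C)=C[C@H](OC(=O)c3ccccc3)[C@@]12C | intermediate
23 | 1α-acetoxy-8β-benzoyloxy-4α-(4-hydroxybenzoyloxy)-3α-isopropyl-6,8aβ-dimethyl-1,2,3,3aα,4,5,8,8a-octahydroazulen-3β-ol (CNP0316187.1) | CC(=O)O[C@H]1C[C@@](O)(C(C)C)[C@@H]2[C@@H](OC(=O)c3ccc(O)cc3)CC(C)=C[C@H](OC(=O)c3ccccc3)[C@@]12C | target

**Step count and risks**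

Total step count: 17. Longest linear sequence: 17 steps (1 and 2 to 23).

Steps most likely to fail:

Step 4. The carbenoid may be diverted into 1,5 C–H insertion at the isopropyl methine or into 1,2-hydride migration, or may add to the arene with incomplete facial control by C3. The fallback introduces the isopropyl group after the ring expansion and sets the absolute configuration with the catalyst. It sets out from boronic acid 1. Rh(I)-catalysed conjugate addition to ethyl acrylate should give ethyl 3-(2-methoxy-4-methylphenyl)propanoate F1, and saponification 3-(2-methoxy-4-methylphenyl)propanoic acid F2. Oxalyl chloride should give the acid chloride F3 and diazoethane 2-diazo-5-(2-methoxy-4-methylphenyl)pentan-3-one F4. An enantioselective Buchner reaction with Cu(MeCN)4PF6, a C2-symmetric bis(oxazoline) and NaBARF should pass through the norcaradiene F5 to 4-methoxy-6,8aβ-dimethyl-3,8a-dihydroazulen-1(2H)-one F6. Acetal exchange as in step 5 should give the trans-fused ketal F7, IBX the cyclopentenone F8, and conjugate addition of iPr2CuLi the 3β-isopropyl ketone F9 (the C3 epimer of 9). The dehydrogenation of step 6 then converts F9 into 10, where the route is rejoined.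

Step 7. Hydroperoxide addition may show poor facial selectivity, or the base may deconjugate the enone and epimerise C3a through the dienolate. The fallback delivers the oxygen from a hydroxyl group. From 10, Luche reduction from the α face should give 4,4-ethylenedioxy-3-isopropyl-6,8aβ-dimethyl-1,3aα,4,8a-tetrahydroazulen-1β-ol F10. VO(acac)2/t-BuOOH epoxidation syn to the hydroxyl should give the 2β,3β-epoxy-1β-alcohol F11, and Dess–Martin oxidation returns to epoxy ketone 11.

Step 14. The allylic oxyphosphonium ion may ionise (loss of stereochemical integrity, allylic transposition) or fail to undergo SN2 at the neopentyl centre; the step would also suffer from any lack of α selectivity in step 12. The fallback inverts C8 by oxidation and reduction and converges both C8 epimers. From 17, directed reduction as in step 15 should give 1α-acetoxy-3α-isopropyl-6,8aβ-dimethyl-1,2,3,3aα,4,5,8,8a-octahydroazulene-3β,4α,8α-triol F12. MnO2 should oxidise only the allylic C8 hydroxyl to give the 4α-hydroxy-6-en-8-one F13. EDC/DMAP coupling with 21 should give the 4α-(4-acetoxybenzoate) enone F14, and Luche reduction at −78 °C from the α face the 8β-alcohol F15. Benzoyl chloride/pyridine then gives 22.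

**Further compounds**

F1 | step 4 | ethyl 3-(2-methoxy-4-methylphenyl)propanoate | CCOC(=O)CCc1ccc(C)cc1OC
F2 | step 4 | 3-(2-methoxy-4-methylphenyl)propanoic acid | OC(=O)CCc1ccc(C)cc1OC
F3 | step 4 | 3-(2-methoxy-4-methylphenyl)propanoyl chloride | ClC(=O)CCc1ccc(C)cc1OC
F4 | step 4 | 2-diazo-5-(2-methoxy-4-methylphenyl)pentan-3-one | CC(=[N+]=[N-])C(=O)CCc1ccc(C)cc1OC
F5 | step 4 | norcaradiene valence isomer of F6 | O=C1CC[C@@]23C(OC)=CC(C)=C[C@@H]2[C@@]13C
F6 | step 4 | 4-methoxy-6,8aβ-dimethyl-3,8a-dihydroazulen-1(2H)-one | O=C1CCC2=C(OC)C=C(C)C=C[C@@]12C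
F7 | step 4 | 4,4-ethylenedioxy-6,8aβ-dimethyl-2,3,3aα,4-tetrahydroazulen-1(8aH)-one | O=C1CC[C@@H]2C3(OCCO3)C=C(C)C=C[C@@]12C
F8 | step 4 | 4,4-ethylenedioxy-6,8aβ-dimethyl-3aα,4-dihydroazulen-1(8aH)-one | O=C1C=C[C@@H]2C3(OCCO3)C=C(C)C=C[C@@]12C
F9 | step 4 | 4,4-ethylenedioxy-3β-isopropyl-6,8aβ-dimethyl-2,3,3aα,4-tetrahydroazulen-1(8aH)-one | O=C1C[C@H](C(C)C)[C@@H]2C3(OCCO3)C=C(C)C=C[C@@]12C
F10 | step 7 | 4,4-ethylenedioxy-3-isopropyl-6,8aβ-dimethyl-1,3aα,4,8a-tetrahydroazulen-1β-ol | O[C@@H]1C=C(C(C)C)[C@@H]2C3(OCCO3)C=C(C)C=C[C@@]12C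
F11 | step 7 | 2β,3β-epoxy-4,4-ethylenedioxy-3α-isopropyl-6,8aβ-dimethyl-1,2,3,3aα,4,8a-hexahydroazulen-1β-ol | O[C@@H]1[C@@H]3O[C@]3(C(C)C)[C@@H]2C4(OCCO4)C=C(C)C=C[C@@]12C
F12 | step 14 | 1α-acetoxy-3α-isopropyl-6,8aβ-dimethyl-1,2,3,3aα,4,5,8,8a-octahydroazulene-3β,4α,8α-triol | CC(=O)O[C@H]1C[C@@](O)(C(C)C)[C@@H]2[C@@H](O)CC(C)=C[C@@H](O)[C@@]12C
F13 | step 14 | 1α-acetoxy-3β,4α-dihydroxy-3α-isopropyl-6,8aβ-dimethyl-2,3,3aα,4,5,8a-hexahydroazulen-8(1H)-one | CC(=O)O[C@H]1C[C@@](O)(C(C)C)[C@@H]2[C@@H](O)CC(C)=CC(=O)[C@@]12C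
F14 | step 14 | 1α-acetoxy-4α-(4-acetoxybenzoyloxy)-3β-hydroxy-3α-isopropyl-6,8aβ-dimethyl-2,3,3aα,4,5,8a-hexahydroazulen-8(1H)-one | CC(=O)O[C@H]1C[C@@](O)(C(C)C)[C@@H]2[C@@H](OC(=O)c3ccc(OC(C)=O)cc3)CC(C)=CC(=O)[C@@]12C
F15 | step 14 | 1α-acetoxy-4α-(4-acetoxybenzoyloxy)-3α-isopropyl-6,8aβ-dimethyl-1,2,3,3aα,4,5,8,8a-octahydroazulene-3β,8β-diol | CC(=O)O[C@H]1C[C@@](O)(C(C)C)[C@@H]2[C@@H](OC(=O)c3ccc(OC(C)=O)cc3)CC(C)=C[C@H](O)[C@@]12C
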